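The data were generated by integration with constants of no real substance; scatter was added.

The pitfall with a stalled target is to read the stall as a shortage and top something up. You have this winter flask, followed so far, and an earlier noon run:

the same everywhere: starting material 0.20 M
- winter: first nucleophile 0.30 M; second nucleophile 0.14 M; protic impurity 4 mM; temperature 25 °C; the very flask that is asked about, followed so far
- noon: first nucleophile 0.30 M; second nucleophile 0.14 M; protic impurity 4 mM; temperature 31 °C; run made earlier
- flask: first nucleophile 0.300 M; second nucleophile 0.140 M; protic impurity 4.00 mM; temperature 25 °C; time 30 h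

| run | time / h | target / % | starting material / % |
|---|---|---|---|
| winter | 1.00 | 7 | 73 |
| winter | 3.00 | 9 | 41 |
| winter | 5.00 | 17 | 28 |
| winter | 8.00 | 16 | 14 |
| winter | 10.0 | 22 | 7 |
| winter | 15.0 | 22 | 5 |
| winter | 20.0 | 20 | 3 |
| noon | 1.00 | 6 | 56 |
| noon | 3.00 | 16 | 22 |
| noon | 5.00 | 21 | 10 |
| noon | 8.00 | 24 | 5 |
| noon | 10.0 | 24 | 7 |
| noon | 15.0 | 26 | 2 |
| noon | 20.0 | 32 | 3 |

(scatter of a reading: 1.5 percentage points)

- elm: at 30 h add second nucleophile, 50.0 % of the amount charged, then wait 10 h
- ash: at 30 h take out 90 % of the target then present, then wait 10 h
- oak: change nothing and wait 10 h more
- birch: at 30 h raise the temperature by 20 K, then wait 10 h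

- target that was removed still counts
- the analysis behind the earlier runs scatters by 1.5 percentage points, standard deviation
- additions bring no volume worth counting

1. target, in percent of the starting material first charged, at 30 h
2. the option that brings most further target ("none" if no option brings more than 2 percentage points) (elm / ash / oak / birch / none)
3. target present, with what was taken out counted in, in percent of the starting material first charged, after elm
4. target present, with what was taken out counted in, in percent of the starting material first charged, after oak

My own reckoning asks how reacted starting material divides. Noon has 22 % starting material left at 3.00 h against winter's 41 %, less, so it runs ahead, and I pool the last three readings of both runs. Of the starting material gone in those readings, 25.5 % shows up as target, a reading pooled over both temperatures. That gives the target odds, a reading of selectivity: target made against the remainder of the reacted starting material, here 0.342. Taking winter's 3 % at 20.0 h as what is left, I expect 24.7 % at 30 h. Turning winter's last starting material over at the same share brings about 0.76 percentage points, and the bar stands at 2 points, so I would say none.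

The forecast gives 24.5 %, 26.5 % after oak, and 36 % after elm, which it chooses: “More nucleophile should then give the largest gain”. On the choice we differ.

The flask gives 24.6 %, and the best option is birch, with 15 points against 0.92 points for elm, which ends at 25.5 %, and 1.5 points for oak, which ends at 26.0 %.

    starting material ⇌ intermediate (K = 0.00150, k = 0.252 h⁻¹, Ea = 93.0 kJ mol⁻¹, ΔH = 11.0 kJ mol⁻¹)
    first nucleophile + intermediate → target (k = 398 M⁻¹ h⁻¹, Ea = 66.0 kJ mol⁻¹)
    second nucleophile + intermediate → other capture product (k = 2440 M⁻¹ h⁻¹, Ea = 57.0 kJ mol⁻¹)
    starting material + protic impurity → quenched substrate (k = 109 M⁻¹ h⁻¹, Ea = 55.0 kJ mol⁻¹)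
    starting material ⇌ dormant form (K = 4.45, k = 0.0931 h⁻¹, Ea = 103 kJ mol⁻¹, ΔH = −63.0 kJ mol⁻¹)
    (constants at 25 °C)

At 30.0 h this flask holds 24.5 % as dormant form, which the odds count in the remainder, and its own odds come to 0.336. Now take the neighbour flask charged with 0.24 M of second nucleophile, the rival capture partner in the equations. As an estimate, with the first nucleophile held, scaling the read odds by 0.140 M over 0.24 M gives 0.199, and with 1.8 % starting material left, that reckons to 16.3 % target. That neighbour flask stands at 15.6 % at 30.0 h.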